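**Strategy.** Everything rests on cutting ring C of the flavone at O1–C8a, C4–C4a and O1–C2. This reduces ring A to a C4a–C8a aryne and leaves phenylpropiolic acid as the other partner. The feature used is that ring A bears O1 (on C8a) and the C4 acyl carbon (on C4a) on adjacent atoms, with the C5 methoxy group next to C4a to polarise the triple bond. A single fluoride-triggered operation inserts the aryne into the acid C–O bond and closes the pyranone. The precursor is an ortho-silylaryl triflate (OTf on C8a, SiMe3 on C4a) that already carries the (R)-N-Boc-piperidin-2-yl group on C8 and a benzyl ether on O7.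

Key step: step 10

Remarks
- Flavone numbering is used for rings A and C, and C2' is the piperidine carbon bound to C8. The stereocentre of the target SMILES is R (N > aryl C > CH2 > H). It keeps this descriptor in every N-sulfinyl, N-acyl and N-alkyl intermediate.
- Assumption: the Grignard addition to the sulfinimine follows the usual closed chair model in a non-coordinating solvent, which is not overridden by the ortho MOM ethers. On that model the S-configured auxiliary is the correct one when the alkyl chain is the nucleophile. The configuration is to be confirmed on the adduct before going on.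
- Once the silyl triflate is in place, the material meets no fluoride, no carbonate base and no strong acid until the key step.

**Route**

Step 1
Reactants: 1 5-methoxyresorcinol
Product: 2 1-methoxy-3,5-bis(methoxymethoxy)benzene
Conditions: NaH (2.4 equiv), MOMCl (2.3 equiv), THF–DMF, 0 °C to rt
Reagents that add atoms: chloromethyl methyl ether, COCCl
Why: Williamson-type O-alkylation of both phenoxides gives acetals that survive organolithium, Grignard and hydride bases, act as the strongest ortho-directing groups on the ring in step 2 and leave under the same mild acid as the sulfinyl group in step 6.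

Step 2
Reactants: 2 1-methoxy-3,5-bis(methoxymethoxy)benzene
Product: 4 4-methoxy-2,6-bis(methoxymethoxy)benzaldehyde, via ortho-lithiated arene 3 (not isolated)
Conditions: n-BuLi, TMEDA, THF, 0 °C; DMF, 0 °C to rt; H2O
Reagents that add atoms: N,N-dimethylformamide, CN(C)C=O
Why: Directed ortho-metalation should occur at the one carbon flanked by two chelating MOM ethers rather than at the MOM/OMe-flanked sites, and trapping with DMF installs the aldehyde para to the methoxy group.

Step 3
Reactants: 4 4-methoxy-2,6-bis(methoxymethoxy)benzaldehyde; 5 (S)-tert-butanesulfinamide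
Product: 6 (S,E)-N-[4-methoxy-2,6-bis(methoxymethoxy)benzylidene]-2-methylpropane-2-sulfinamide
Conditions: Ti(OEt)4 (2 equiv), THF, 50 °C
Reagents that add atoms: none
Why: Ti(OEt)4 serves as Lewis acid and water scavenger in the standard aldehyde–sulfinamide condensation, which tolerates di-ortho-substituted benzaldehydes, gives only the E-imine and leaves the sulfur stereocentre untouched.

Step 4
Reactants: 6 (S,E)-sulfinimine; 7 1-bromo-4-chlorobutane
Product: 9 (S)-N-{(1R)-5-chloro-1-[4-methoxy-2,6-bis(methoxymethoxy)phenyl]pentyl}-2-methylpropane-2-sulfinamide, via 4-chlorobutylmagnesium bromide 8 (not isolated)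
Conditions: 7, Mg, Et2O, 30 °C; added to 6, CH2Cl2, −48 °C; aq. NH4Cl; chromatography to a single diastereomer
Reagents that add atoms: none
Why: Magnesium inserts selectively into the C–Br bond, and 1,2-addition of the Grignard reagent to the tert-butanesulfinyl aldimine should pass through the closed six-membered chair transition state (Mg on the sulfinyl oxygen, tert-butyl and aryl equatorial), which for S-configured sulfur delivers the alkyl group to the Re face of C=N and sets C1 as R.

Step 5
Reactants: 9 (S,1R)-chloroalkyl sulfinamide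
Product: 10 (2R)-1-[(S)-tert-butylsulfinyl]-2-[4-methoxy-2,6-bis(methoxymethoxy)phenyl]piperidine
Conditions: NaH, DMF, 0 °C to rt
Reagents that add atoms: none
Why: Deprotonation of the sulfinamide N–H and 6-exo-tet SN2 displacement of the primary chloride close the piperidine without touching the C–N stereocentre, while all phenols are still masked.

Step 6
Reactants: 10 (S,2R)-N-sulfinylpiperidine
Product: 12 tert-butyl (R)-2-(2,6-dihydroxy-4-methoxyphenyl)piperidine-1-carboxylate, via piperidinium chloride 11 (not isolated)
Conditions: HCl (4 M in dioxane), MeOH (dilute), 0 °C to rt; evaporate; Boc2O (1.05 equiv), NaHCO3, THF–H2O, rt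
Reagents that add atoms: di-tert-butyl dicarbonate, CC(C)(C)OC(=O)OC(=O)OC(C)(C)C
Why: Acid methanolysis cleaves the N–S bond and both MOM acetals in one operation at or below room temperature, where the protonated nitrogen is a poor leaving group and the electron-rich benzylic C–N bond should not ionise, and the amine is then converted into its carbamate under bicarbonate conditions that leave the phenols free.

Step 7
Reactants: 12 N-Boc resorcinol
Product: 13 tert-butyl (R)-2-(3-bromo-2,6-dihydroxy-4-methoxyphenyl)piperidine-1-carboxylate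
Conditions: NBS (1.0 equiv), MeCN, −30 °C to 0 °C
Reagents that add atoms: N-bromosuccinimide, O=C1CCC(=O)N1Br
Why: In this electrophilic aromatic bromination the two open ring positions are interchanged by rotation about the aryl–C2' bond, so only one monobromide is possible, and the halogen at the same time makes the two phenols different.

Step 8
Reactants: 13 bromoresorcinol
Product: 18 tert-butyl (R)-2-[6-hydroxy-4-methoxy-3-(trimethylsilyl)-2-(trifluoromethanesulfonyloxy)phenyl]piperidine-1-carboxylate, via bis(silyl ether) 14 (not isolated), via aryllithium 15 (not isolated), via lithium phenoxide 16 (not isolated), via silyl ether triflate 17 (not isolated)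
Conditions: (Me3Si)2NH, THF, 65 °C, evaporate; n-BuLi (1.1 equiv), THF, −78 °C; Tf2O (1.2 equiv), −78 °C; aq. NaHCO3; MeOH, cat. AcOH, 0 °C
Reagents that add atoms: hexamethyldisilazane, C[Si](C)(C)N[Si](C)(C)C; trifluoromethanesulfonic anhydride, O=S(=O)(OS(=O)(=O)C(F)(F)F)C(F)(F)F
Why: This is the standard ortho-bromophenol to ortho-silylaryl triflate sequence, in which bromine–lithium exchange outruns attack on the carbamate at −78 °C, the aryllithium takes SiMe3 from the only adjacent oxygen by a 1,3 O-to-C shift (retro-Brook rearrangement), the released phenoxide is sulfonylated, and the remote aryl silyl ether is removed by weakly acidic methanolysis because fluoride would fire the aryne.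

Step 9
Reactants: 18 phenolic silyl triflate
Product: 19 tert-butyl (R)-2-[6-(benzyloxy)-4-methoxy-3-(trimethylsilyl)-2-(trifluoromethanesulfonyloxy)phenyl]piperidine-1-carboxylate
Conditions: BnOH (1.2 equiv), PPh3, DIAD, THF, 0 °C to rt
Reagents that add atoms: benzyl alcohol, OCc1ccccc1
Why: Mitsunobu etherification of the remaining phenol with a primary alcohol runs under essentially neutral conditions, so neither carbonate nor acid reaches the silyl triflate or the acid-labile aryl–silicon bond, and the ether installed is inert to hot CsF.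

Step 10
Reactants: 19 ortho-silylaryl triflate; 20 phenylpropiolic acid
Product: 24 tert-butyl (R)-2-[7-(benzyloxy)-5-methoxy-4-oxo-2-phenyl-4H-chromen-8-yl]piperidine-1-carboxylate, via C4a–C8a aryne 21 (not isolated), via C4a carbanion ester 22 (not isolated), via ynone phenoxide 23 (not isolated)
Conditions: 20 (1.5 equiv), CsF (5 equiv), THF (0.05 M), 125 °C, sealed tube
Reagents that add atoms: none
Why: Fluoride attacks the SiMe3 group on C4a and triflate leaves C8a, releasing aryne 21 slowly because CsF is barely soluble in THF; the carboxylate of 20 adds through oxygen to C8a, the aryl anion 22 thus placed on C4a attacks the neighbouring ester carbonyl, and O-to-C acyl transfer through a four-membered transition structure gives the ortho-acyl phenoxide 23. The closest known reaction type is the insertion of arynes into the C–O bond of carboxylic acids, which ends at ortho-hydroxyaryl ketones with simple acids and runs on to flavones with 3-arylpropiolic acids; heat and an aprotic ether favour acyl transfer over plain protonation to the aryl ester. Ring C closes by 6-endo-dig oxa-Michael addition of the C8a phenoxide to the ynone β-carbon (C2) followed by protonation at C3, the polarisation of the ynone favouring this mode over 5-exo closure to an aurone. No stereocentre is formed, and C2' is not acidic towards CsF and sits next to a free phenoxide only for the lifetime of 23, so its R configuration should persist. The selectivity required is regiochemical: the inductively withdrawing 5-OMe beside C4a distorts the aryne so that C8a is the more electrophilic terminus and charge builds on C4a, and a small oxygen nucleophile should tolerate the branched C8 substituent. Chemoselectivity rests on nitrogen being a non-basic tertiary carbamate and O7 a benzyl ether, which leaves the carboxylate, used in excess, as the only good nucleophile in the flask.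

Step 11
Reactants: 24 N-Boc O-benzyl flavone
Product: 26 (R)-7-(benzyloxy)-5-methoxy-8-(1-methylpiperidin-2-yl)-2-phenyl-4H-chromen-4-one, via secondary amine trifluoroacetate 25 (not isolated)
Conditions: TFA–CH2Cl2 (1:4), 0 °C; evaporate; 37% aq. HCHO, NaBH(OAc)3, ClCH2CH2Cl, rt; aq. NaHCO3
Reagents that add atoms: formaldehyde, C=O
Why: Acidolysis of the tert-butyl carbamate followed by reductive amination (NaBH(OAc)3 does not reduce the chromone carbonyl) methylates nitrogen while O7 is still benzylated, so no aminomethylation or hydroxymethylation of a free phenolic ring can occur and the stereocentre is never part of a free ortho-hydroxybenzylamine under acid.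

Step 12
Reactants: 26 N-methyl O-benzyl flavone
Product: 27 (R)-7-hydroxy-5-methoxy-8-(1-methylpiperidin-2-yl)-2-phenyl-4H-chromen-4-one (target)
Conditions: H2 (1 atm), 10% Pd/C, MeOH–EtOAc, AcOH (1 equiv), rt, stopped after one equivalent of H2
Reagents that add atoms: none
Why: Catalytic hydrogenolysis of the aryl benzyl ether at room temperature should be faster than reduction of C2=C3 or cleavage of the hindered benzylic C–N bond, avoids Lewis acids that would cleave the peri 5-OMe group, and is mild enough to prevent racemisation by reversible ring opening to an ortho-quinone methide.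

**Compound list**

1 | 5-methoxyresorcinol | COc1cc(O)cc(O)c1 | starting material
2 | 1-methoxy-3,5-bis(methoxymethoxy)benzene | COCOc1cc(OC)cc(OCOC)c1 | intermediate
3 | [4-methoxy-2,6-bis(methoxymethoxy)phenyl]lithium | [Li]c1c(OCOC)cc(OC)cc1OCOC | intermediate (not isolated)
4 | 4-methoxy-2,6-bis(methoxymethoxy)benzaldehyde | O=Cc1c(OCOC)cc(OC)cc1OCOC | intermediate
5 | (S)-tert-butanesulfinamide | CC(C)(C)[S@](=O)N | starting material
6 | (S,E)-N-[4-methoxy-2,6-bis(methoxymethoxy)benzylidene]-2-methylpropane-2-sulfinamide | CC(C)(C)[S@](=O)/N=C/c1c(OCOC)cc(OC)cc1OCOC | intermediate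
7 | 1-bromo-4-chlorobutane | ClCCCCBr | starting material
8 | 4-chlorobutylmagnesium bromide | ClCCCC[Mg]Br | intermediate (not isolated)
9 | (S)-N-{(1R)-5-chloro-1-[4-methoxy-2,6-bis(methoxymethoxy)phenyl]pentyl}-2-methylpropane-2-sulfinamide | CC(C)(C)[S@](=O)N[C@H](CCCCCl)c1c(OCOC)cc(OC)cc1OCOC | intermediate
10 | (2R)-1-[(S)-tert-butylsulfinyl]-2-[4-methoxy-2,6-bis(methoxymethoxy)phenyl]piperidine | CC(C)(C)[S@](=O)N1CCCC[C@@H]1c1c(OCOC)cc(OC)cc1OCOC | intermediate
11 | (R)-2-(2,6-dihydroxy-4-methoxyphenyl)piperidinium chloride | COc1cc(O)c([C@H]2CCCCN2)c(O)c1.Cl | intermediate (not isolated)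
12 | tert-butyl (R)-2-(2,6-dihydroxy-4-methoxyphenyl)piperidine-1-carboxylate | COc1cc(O)c([C@H]2CCCCN2C(=O)OC(C)(C)C)c(O)c1 | intermediate
13 | tert-butyl (R)-2-(3-bromo-2,6-dihydroxy-4-methoxyphenyl)piperidine-1-carboxylate | COc1cc(O)c([C@H]2CCCCN2C(=O)OC(C)(C)C)c(O)c1Br | intermediate
14 | tert-butyl (R)-2-[3-bromo-4-methoxy-2,6-bis(trimethylsilyloxy)phenyl]piperidine-1-carboxylate | COc1cc(O[Si](C)(C)C)c([C@H]2CCCCN2C(=O)OC(C)(C)C)c(O[Si](C)(C)C)c1Br | intermediate (not isolated)
15 | {3-[(R)-1-(tert-butoxycarbonyl)piperidin-2-yl]-6-methoxy-2,4-bis(trimethylsilyloxy)phenyl}lithium | COc1cc(O[Si](C)(C)C)c([C@H]2CCCCN2C(=O)OC(C)(C)C)c(O[Si](C)(C)C)c1[Li] | intermediate (not isolated)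
16 | lithium 2-[(R)-1-(tert-butoxycarbonyl)piperidin-2-yl]-5-methoxy-6-(trimethylsilyl)-3-(trimethylsilyloxy)phenoxide | COc1cc(O[Si](C)(C)C)c([C@H]2CCCCN2C(=O)OC(C)(C)C)c([O-])c1[Si](C)(C)C.[Li+] | intermediate (not isolated)
17 | tert-butyl (R)-2-[4-methoxy-3-(trimethylsilyl)-2-(trifluoromethanesulfonyloxy)-6-(trimethylsilyloxy)phenyl]piperidine-1-carboxylate | COc1cc(O[Si](C)(C)C)c([C@H]2CCCCN2C(=O)OC(C)(C)C)c(OS(=O)(=O)C(F)(F)F)c1[Si](C)(C)C | intermediate (not isolated)
18 | tert-butyl (R)-2-[6-hydroxy-4-methoxy-3-(trimethylsilyl)-2-(trifluoromethanesulfonyloxy)phenyl]piperidine-1-carboxylate | COc1cc(O)c([C@H]2CCCCN2C(=O)OC(C)(C)C)c(OS(=O)(=O)C(F)(F)F)c1[Si](C)(C)C | intermediate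
19 | tert-butyl (R)-2-[6-(benzyloxy)-4-methoxy-3-(trimethylsilyl)-2-(trifluoromethanesulfonyloxy)phenyl]piperidine-1-carboxylate | COc1cc(OCc2ccccc2)c([C@H]2CCCCN2C(=O)OC(C)(C)C)c(OS(=O)(=O)C(F)(F)F)c1[Si](C)(C)C | intermediate
20 | phenylpropiolic acid | OC(=O)C#Cc1ccccc1 | starting material
21 | tert-butyl (R)-2-[6-(benzyloxy)-4-methoxy-2,3-didehydrophenyl]piperidine-1-carboxylate (C4a–C8a aryne) | COC1=CC(OCc2ccccc2)=C([C@H]2CCCCN2C(=O)OC(C)(C)C)C#C1 | intermediate (not isolated)
22 | cesium salt of the C4a aryl anion of the C8a O-aryl phenylpropiolate | COc1cc(OCc2ccccc2)c([C@H]2CCCCN2C(=O)OC(C)(C)C)c(OC(=O)C#Cc2ccccc2)[c-]1.[Cs+] | intermediate (not isolated)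
23 | cesium 3-(benzyloxy)-2-[(R)-1-(tert-butoxycarbonyl)piperidin-2-yl]-5-methoxy-6-(3-phenylprop-2-ynoyl)phenoxide | COc1cc(OCc2ccccc2)c([C@H]2CCCCN2C(=O)OC(C)(C)C)c([O-])c1C(=O)C#Cc1ccccc1.[Cs+] | intermediate (not isolated)
24 | tert-butyl (R)-2-[7-(benzyloxy)-5-methoxy-4-oxo-2-phenyl-4H-chromen-8-yl]piperidine-1-carboxylate | COc1cc(OCc2ccccc2)c([C@H]2CCCCN2C(=O)OC(C)(C)C)c2oc(-c3ccccc3)cc(=O)c12 | intermediate
25 | (R)-7-(benzyloxy)-5-methoxy-2-phenyl-8-(piperidin-2-yl)-4H-chromen-4-one trifluoroacetate | COc1cc(OCc2ccccc2)c([C@H]2CCCCN2)c2oc(-c3ccccc3)cc(=O)c12.OC(=O)C(F)(F)F | intermediate (not isolated)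
26 | (R)-7-(benzyloxy)-5-methoxy-8-(1-methylpiperidin-2-yl)-2-phenyl-4H-chromen-4-one | COc1cc(OCc2ccccc2)c([C@H]2CCCCN2C)c2oc(-c3ccccc3)cc(=O)c12 | intermediate
27 | (R)-7-hydroxy-5-methoxy-8-(1-methylpiperidin-2-yl)-2-phenyl-4H-chromen-4-one | COc1cc(O)c([C@H]2CCCCN2C)c2oc(-c3ccccc3)cc(=O)c12 | target

**Totals.** Total step count: 12. Longest linear sequence: 12 steps (1 to 27).

**Steps most likely to fail**

1. Step 10.
- Risks:
  - The aryl anion may be protonated before acyl transfer, so that only O-arylation occurs.
  - The bulky C8 substituent may deflect the carboxylate to C4a.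
  - The carbamate carbonyl oxygen may capture C8a internally with loss of the tert-butyl group.
  - The acid may decarboxylate, or the Boc group may be lost thermally.
- Fallback (sets out from 13, comes back at 27): the C4a–C4 bond is made by acylating an aryllithium, and O1 is kept from the phloroglucinol oxygen.
  - Both phenols of 13 are masked (MOMCl, iPr2NEt, CH2Cl2) to give tert-butyl (R)-2-[3-bromo-4-methoxy-2,6-bis(methoxymethoxy)phenyl]piperidine-1-carboxylate F1.
  - Bromine–lithium exchange (n-BuLi, THF, −78 °C) gives the corresponding 3-lithio arene F2.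
  - F2 is acylated with N-methoxy-N-methyl-3-phenylprop-2-ynamide F3 (made from 20, MeNHOMe·HCl and carbonyldiimidazole) to give the aryl ynone F4 after an NH4Cl quench.
  - HCl in MeOH removes both MOM groups and the Boc group. Only the oxygen ortho to the ketone can reach the alkyne, and brief K2CO3 treatment completes the 6-endo closure to (R)-7-hydroxy-5-methoxy-2-phenyl-8-(piperidin-2-yl)-4H-chromen-4-one F5.
  - Reductive methylation (aq. HCHO, NaBH(OAc)3) then gives 27.

2. Step 8.
- Risks:
  - Sulfonylation of the lithium phenoxide, flanked by SiMe3 and the piperidinyl group, may be incomplete at −78 °C.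
  - The remote silyl ether may be lost early.
  - The butyllithium may attack the carbamate competitively.
- Fallback (sets out from 13, comes back at 19): silyl migration and sulfonylation are uncoupled, and the order of the two O-functionalisations is reversed.
  - The sequence is run through 14 and 15 as far as 16 and quenched with AcOH in MeOH. This gives the C-silylated resorcinol tert-butyl (R)-2-[2,6-dihydroxy-4-methoxy-3-(trimethylsilyl)phenyl]piperidine-1-carboxylate F6.
  - The two phenols of F6 differ strongly in steric access. Mitsunobu benzylation with one equivalent of BnOH should therefore take the open one and give tert-butyl (R)-2-[6-(benzyloxy)-2-hydroxy-4-methoxy-3-(trimethylsilyl)phenyl]piperidine-1-carboxylate F7.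
  - The remaining hindered phenol is then triflated without a low-temperature limit (Tf2O, pyridine, CH2Cl2, 0 °C to rt) to give 19.

3. Step 4.
- Risks:
  - Facial selectivity may be poor or inverted if the ortho MOM oxygens compete with the sulfinyl oxygen for magnesium.
  - Addition to the twisted, di-ortho-substituted imine may be sluggish.
- Fallback (sets out from 3, comes back at 11): the polarity of the C–C bond formation is inverted.
  - Purchased 5-chloropentanal and (R)-tert-butanesulfinamide are condensed (CuSO4, CH2Cl2) to give (R,E)-N-(5-chloropentylidene)-2-methylpropane-2-sulfinamide F8.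
  - Aryllithium 3 is transmetalated with MgBr2·OEt2 to [4-methoxy-2,6-bis(methoxymethoxy)phenyl]magnesium bromide F9.
  - F9 is added to F8 in CH2Cl2–toluene at −48 °C. By the same closed model, R-configured sulfur and an aryl nucleophile should give the (R)-sulfinyl (1R)-adduct F10.
  - NaH in DMF closes the ring to the (R)-sulfinyl (2R)-piperidine F11.
  - The conditions of step 6 lead to 11 and on to 12.

**Further compounds**

F1 | step 10 | tert-butyl (R)-2-[3-bromo-4-methoxy-2,6-bis(methoxymethoxy)phenyl]piperidine-1-carboxylate | COc1cc(OCOC)c([C@H]2CCCCN2C(=O)OC(C)(C)C)c(OCOC)c1Br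
F2 | step 10 | {3-[(R)-1-(tert-butoxycarbonyl)piperidin-2-yl]-6-methoxy-2,4-bis(methoxymethoxy)phenyl}lithium | COc1cc(OCOC)c([C@H]2CCCCN2C(=O)OC(C)(C)C)c(OCOC)c1[Li]
F3 | step 10 | N-methoxy-N-methyl-3-phenylprop-2-ynamide | CON(C)C(=O)C#Cc1ccccc1
F4 | step 10 | tert-butyl (R)-2-[4-methoxy-2,6-bis(methoxymethoxy)-3-(3-phenylprop-2-ynoyl)phenyl]piperidine-1-carboxylate | COc1cc(OCOC)c([C@H]2CCCCN2C(=O)OC(C)(C)C)c(OCOC)c1C(=O)C#Cc1ccccc1
F5 | step 10 | (R)-7-hydroxy-5-methoxy-2-phenyl-8-(piperidin-2-yl)-4H-chromen-4-one | COc1cc(O)c([C@H]2CCCCN2)c2oc(-c3ccccc3)cc(=O)c12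
F6 | step 8 | tert-butyl (R)-2-[2,6-dihydroxy-4-methoxy-3-(trimethylsilyl)phenyl]piperidine-1-carboxylate | COc1cc(O)c([C@H]2CCCCN2C(=O)OC(C)(C)C)c(O)c1[Si](C)(C)C
F7 | step 8 | tert-butyl (R)-2-[6-(benzyloxy)-2-hydroxy-4-methoxy-3-(trimethylsilyl)phenyl]piperidine-1-carboxylate | COc1cc(OCc2ccccc2)c([C@H]2CCCCN2C(=O)OC(C)(C)C)c(O)c1[Si](C)(C)C
F8 | step 4 | (R,E)-N-(5-chloropentylidene)-2-methylpropane-2-sulfinamide | CC(C)(C)[S@@](=O)/N=C/CCCCCl
F9 | step 4 | [4-methoxy-2,6-bis(methoxymethoxy)phenyl]magnesium bromide | Br[Mg]c1c(OCOC)cc(OC)cc1OCOC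
F10 | step 4 | (R)-N-{(1R)-5-chloro-1-[4-methoxy-2,6-bis(methoxymethoxy)phenyl]pentyl}-2-methylpropane-2-sulfinamide | CC(C)(C)[S@@](=O)N[C@H](CCCCCl)c1c(OCOC)cc(OC)cc1OCOC
F11 | step 4 | (2R)-1-[(R)-tert-butylsulfinyl]-2-[4-methoxy-2,6-bis(methoxymethoxy)phenyl]piperidine | CC(C)(C)[S@@](=O)N1CCCC[C@@H]1c1c(OCOC)cc(OC)cc1OCOC
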